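**Plan**

- Feature used: the ring ketone C9 carries on its α-carbon C8 the exocyclic hydroxymethyl group. With a temporary C7=C8 double bond, C8–C9 becomes the bond between an alkenyl carbon and a carbinol carbon, so the 14-membered carbocycle can be closed there by adding a C8 alkenylchromium to a C9 aldehyde.
- Cuts: C8–C9 (ring closure), then C1=C2 (Horner–Wadsworth–Emmons), C14–C1 (phosphonate addition) and C7=C8 (iodo-Wittig).
- Forward: fragment A (C9–C14 plus C1, from (R)-citronellal) and fragment B (C2–C8, from nerol, carrying the epoxide ring) are joined at C1=C2; the chain is then closed at C8–C9 to the only carbocycle.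
- Stereochemistry: C12 from (R)-citronellal; C13 by D-proline aminoxylation; C3/C4 by Sharpless epoxidation of nerol; 1E from the olefination.
- C8: the ring closure sets a temporary 9S carbinol (chiral ligand), which directs hydrogenation of the temporary C7=C8 bond to give 8S and is then oxidised to the ketone.

Key step: step 17

Numbering: ring carbons C1 (isopropyl-bearing alkene carbon), C2 (=CH), C3 (epoxide CH), C4 (epoxide C–CH3), C5–C7 (CH2), C8 (CH bearing C15H2OH), C9 (C=O), C10, C11, C12 (CH–CH3), C13 (CH–OH), C14 (C=O); the target is 1E,3S,4R,8S,12R,13S.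

Assumption: in the fallback for step 17 (an intermolecular chromium/nickel coupling, described under Count and risks), the (R)-configured sulfonamide ligand gives the open-chain 9S carbinol (the usual facial model of this ligand class); if the sense proves reversed, the (S)-ligand is used and nothing else changes.

**Step 1**
Reactants: 1 1-iodo-2-methylpropane; 2 triethyl phosphite
Product: 3 diethyl (2-methylpropyl)phosphonate
Conditions: neat, 150 °C, EtI distilled off
Reagents that add atoms: none
Why: Michaelis–Arbuzov reaction, in which the phosphite displaces iodide and the phosphonium salt is dealkylated, installing C1 and its isopropyl group as a phosphonate without forming a stereocentre.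

**Step 2**
Reactants: 4 (R)-citronellal
Product: 6 (2S,3R)-2-(anilinooxy)-3,7-dimethyloct-6-en-1-ol, via anilinooxy aldehyde 5 (not isolated)
Conditions: PhNO, D-proline (20 mol%), CHCl3, 4 °C; then NaBH4, EtOH, 0 °C
Reagents that add atoms: nitrosobenzene O=Nc1ccccc1
Why: Proline-catalysed α-aminoxylation through the enamine, in which the carboxylic acid of D-proline delivers the nitroso oxygen to one enamine face and so sets 13S under catalyst control beside the 12R centre from citronellal, followed by borohydride reduction before the α-oxy aldehyde can epimerise.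

**Step 3**
Reactants: 6 (2S,3R)-2-(anilinooxy)-3,7-dimethyloct-6-en-1-ol
Product: 7 (2S,3R)-3,7-dimethyloct-6-ene-1,2-diol
Conditions: Zn, AcOH/THF, rt
Reagents that add atoms: none
Why: Reductive N–O cleavage by zinc in acetic acid, a standard unmasking of aminoxylation products that leaves the stereocentres and the trisubstituted alkene untouched.

**Step 4**
Reactants: 7 (2S,3R)-3,7-dimethyloct-6-ene-1,2-diol
Product: 8 (2S,3R)-3,7-dimethyl-1,2-bis(triethylsilyloxy)oct-6-ene
Conditions: Et3SiCl, imidazole, DMAP (cat.), CH2Cl2, 0 °C to rt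
Reagents that add atoms: chlorotriethylsilane CC[Si](Cl)(CC)CC
Why: Silyl ether formation at both hydroxyls, which protects O13 for the rest of the route and prepares the primary position for direct oxidation.

**Step 5**
Reactants: 8 (2S,3R)-3,7-dimethyl-1,2-bis(triethylsilyloxy)oct-6-ene
Product: 9 (2S,3R)-3,7-dimethyl-2-(triethylsilyloxy)oct-6-enal
Conditions: (COCl)2, DMSO, CH2Cl2, −78 to −40 °C; then Et3N, −78 to 0 °C
Reagents that add atoms: none
Why: Swern oxidation in which the primary triethylsilyl ether is cleaved by the chlorosulfonium salt and oxidised in the same flask while the secondary silyl ether stays, a known selective reaction type run cold to guard the α-silyloxy stereocentre.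

**Step 6**
Reactants: 3 diethyl (2-methylpropyl)phosphonate; 9 (2S,3R)-3,7-dimethyl-2-(triethylsilyloxy)oct-6-enal
Product: 11 β-hydroxyphosphonate (C14–OH; C1 and C14 epimers; 12R,13S), via lithiated phosphonate 10 (not isolated)
Conditions: 3, n-BuLi, THF, −78 °C; then 9, −78 °C; NH4Cl quench at −78 °C
Reagents that add atoms: none
Why: 1,2-Addition of an α-lithiated alkylphosphonate to an aldehyde, which forms the C14–C1 bond; the new centres at C14 and C1 form as mixtures and are removed in steps 7 and 15.

**Step 7**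
Reactants: 11 β-hydroxyphosphonate
Product: 12 β-ketophosphonate (fragment A; C1 epimers; 12R,13S)
Conditions: Dess–Martin periodinane, NaHCO3, CH2Cl2, rt
Reagents that add atoms: none
Why: Dess–Martin oxidation of the β-hydroxyphosphonate to the β-ketophosphonate under buffered, non-epimerising conditions.

**Step 8**
Reactants: 13 nerol
Product: 14 (2S,3R)-2,3-epoxynerol
Conditions: Ti(OiPr)4 (10 mol%), L-(+)-diethyl tartrate (12 mol%), t-BuOOH, 4 Å MS, CH2Cl2, −20 °C
Reagents that add atoms: tert-butyl hydroperoxide CC(C)(C)OO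
Why: Sharpless asymmetric epoxidation, in which the allylic hydroxyl binds titanium so that only the 2,3-alkene reacts, the L-tartrate selects the face giving 3S,4R, and the Z geometry of nerol fixes the cis relation of C2 and C5 on the epoxide.

**Step 9**
Reactants: 14 (2S,3R)-2,3-epoxynerol
Product: 15 triethylsilyl ether of 14
Conditions: Et3SiCl, imidazole, CH2Cl2, 0 °C
Reagents that add atoms: chlorotriethylsilane CC[Si](Cl)(CC)CC
Why: Silyl ether formation at the primary hydroxyl, chosen so that step 14 can oxidise this position directly.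

**Step 10**
Reactants: 15 triethylsilyl ether of 14
Product: 17 3-[(2R,3S)-2-methyl-3-(triethylsilyloxymethyl)oxiran-2-yl]propanal, via ozonide 16 (not isolated)
Conditions: O3, CH2Cl2, −78 °C; then PPh3, −78 °C to rt
Reagents that add atoms: ozone [O-][O+]=O
Why: Ozonolysis of the only C=C bond with reductive work-up, which removes the isopropylidene end and leaves C7 as an aldehyde, the epoxide and silyl ether being inert to ozone.

**Step 11**
Reactants: 17 3-[(2R,3S)-2-methyl-3-(triethylsilyloxymethyl)oxiran-2-yl]propanal; 18 ethyl (triphenylphosphoranylidene)acetate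
Product: 20 ethyl (2Z)-2-iodo-5-[(2R,3S)-2-methyl-3-(triethylsilyloxymethyl)oxiran-2-yl]pent-2-enoate, via iodo ylide 19 (not isolated)
Conditions: 18, N-iodosuccinimide, CH2Cl2, −20 °C; then 17, K2CO3, rt
Reagents that add atoms: N-iodosuccinimide O=C1CCC(=O)N1I
Why: Wittig reaction of the ester-stabilised α-iodo ylide made in the flask by iodination of 18, which places the ester trans to the chain and so should give the 7Z iodoalkene with iodine cis to C6.

**Step 12**
Reactants: 20 ethyl (2Z)-2-iodo-enoate
Product: 21 (2Z)-2-iodo-5-[(2R,3S)-2-methyl-3-(triethylsilyloxymethyl)oxiran-2-yl]pent-2-en-1-ol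
Conditions: i-Bu2AlH, CH2Cl2, −78 °C; aqueous potassium sodium tartrate
Reagents that add atoms: none
Why: 1,2-Reduction of the enoate ester with i-Bu2AlH at low temperature, a standard route to 2-iodoallylic alcohols that leaves the C–I bond, the epoxide and the silyl ether intact.

**Step 13**
Reactants: 21 (2Z)-2-iodoallylic alcohol
Product: 22 tert-butyldimethylsilyl ether of 21
Conditions: t-BuMe2SiCl, imidazole, DMF, rt
Reagents that add atoms: tert-butyldimethylsilyl chloride CC(C)(C)[Si](C)(C)Cl
Why: Silyl ether formation at O15 with a group that survives the Swern, chromium and hydrogenation steps and is removed together with the O13 group at the end.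

**Step 14**
Reactants: 22 tert-butyldimethylsilyl ether of 21
Product: 23 (2R,3R)-3-[(3Z)-5-(tert-butyldimethylsilyloxy)-4-iodopent-3-en-1-yl]-3-methyloxirane-2-carbaldehyde (fragment B)
Conditions: (COCl)2, DMSO, CH2Cl2, −78 to −40 °C; then Et3N, −78 to 0 °C
Reagents that add atoms: none
Why: Swern oxidation that converts the primary triethylsilyl ether directly to the aldehyde as in step 5, the tert-butyldimethylsilyl ether being inert and the epoxide carbon next to the aldehyde not prone to enolise.

**Step 15**
Reactants: 12 β-ketophosphonate; 23 epoxy aldehyde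
Product: 24 seco enone (1E,3S,4R,7Z,12R,13S; C9=CMe2 end; 8-iodo; O13-SiEt3; O15-SiMe2tBu)
Conditions: Ba(OH)2 (activated), THF/H2O (40:1), 0 °C to rt
Reagents that add atoms: none
Why: Horner–Wadsworth–Emmons olefination under mild Ba(OH)2 conditions, which joins the fragments at C1=C2 and should give the 1E enone (C14 carbonyl trans to C3) as the preferred outcome of the stabilised phosphonate.

**Step 16**
Reactants: 24 seco enone
Product: 26 seco aldehyde (C9 aldehyde; otherwise as 24), via vicinal diol 25 (not isolated)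
Conditions: OsO4 (2 mol%), NaIO4, 2,6-lutidine, dioxane/H2O (3:1), rt
Reagents that add atoms: osmium tetroxide O=[Os](=O)(=O)=O; sodium periodate [Na+].[O-]I(=O)(=O)=O
Why: Lemieux–Johnson cleavage, in which OsO4 dihydroxylates the most electron-rich alkene (the isopropylidene end) in preference to the enone and iodoalkene double bonds and periodate cleaves the diol to the C9 aldehyde.

**Step 17**
Reactants: 26 seco aldehyde
Product: 28 macrocyclic allylic alcohol (1E,3S,4R,7Z,9S,12R,13S), via alkenylchromium 27 (not isolated)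
Conditions: CrCl2 (4 equiv), N-[2-(4-isopropyl-4,5-dihydrooxazol-2-yl)-6-methylphenyl]methanesulfonamide (4.4 equiv; whichever enantiomer gives 9S), Et3N (4.4 equiv), NiCl2 (0.2 equiv), THF/MeCN, rt; 26 added by syringe pump to 2 mM
Reagents that add atoms: none
Why: Zerovalent nickel (from NiCl2 and CrCl2) inserts into the C8–I bond and passes the alkenyl group, with retention of the 7Z geometry, to trivalent chromium, and the alkenylchromium 27, which carries the deprotonated chiral sulfonamide ligand, adds to the C9 aldehyde to give the chromium alkoxide of 28. The closest known reaction type is the ligand-controlled asymmetric Nozaki–Hiyama–Kishi macrocyclisation of an alkenyl iodide onto an aldehyde. The 14-membered carbocycle closes in a 14-exo-trig mode (C8 attacks the carbonyl carbon C9, the C=O bond staying outside the ring), and no other ring is formed. The new C9 stereocentre (9S) is set by the chiral ligand on chromium and serves only to direct step 18; C8 is still sp2 at this stage. The step needs chemoselectivity for the aldehyde over the C14 enone and the epoxide, which the low basicity and aldehyde preference of alkenylchromium reagents should secure, and ring closure over oligomerisation, which slow addition to high dilution should secure.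

**Step 18**
Reactants: 28 macrocyclic allylic alcohol
Product: 29 macrocyclic alcohol (1E,3S,4R,8S,9S,12R,13S)
Conditions: H2 (60 bar), [Rh(nbd)(dppb)]BF4 (10 mol%), CH2Cl2, rt
Reagents that add atoms: none
Why: Hydroxyl-directed homogeneous hydrogenation, in which the C9–H bond lies in the alkene plane to avoid allylic 1,3-strain with C6 (cis to C9 on the 7Z alkene), so rhodium bound to the 9S hydroxyl should deliver H2 to the face that makes C8 S, while the enone double bond, with no free hydroxyl nearby, is left.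

**Step 19**
Reactants: 29 macrocyclic alcohol
Product: 30 bis-silyl diketone (1E,3S,4R,8S,12R,13S)
Conditions: Dess–Martin periodinane, NaHCO3, CH2Cl2, 0 °C to rt
Reagents that add atoms: none
Why: Dess–Martin oxidation of the C9 carbinol to the ketone, which erases the temporary stereocentre under buffered conditions that should neither epimerise C8 nor eliminate the β-silyloxy group.

**Step 20**
Reactants: 30 bis-silyl diketone
Product: 31 target CNP0110598.2
Conditions: HF·pyridine, pyridine, THF, 0 °C to rt
Reagents that add atoms: none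
Why: Fluoride-mediated cleavage of both silyl ethers under pyridine-buffered conditions mild enough for the vinyl epoxide, the β-hydroxy ketone and the α-hydroxy enone, which gives the target.

**Compound list**

1 | 1-iodo-2-methylpropane | CC(C)CI | starting material
2 | triethyl phosphite | CCOP(OCC)OCC | starting material
3 | diethyl (2-methylpropyl)phosphonate | CCOP(=O)(CC(C)C)OCC | intermediate
4 | (R)-citronellal, (3R)-3,7-dimethyloct-6-enal | CC(C)=CCC[C@@H](C)CC=O | starting material
5 | (2S,3R)-2-(anilinooxy)-3,7-dimethyloct-6-enal | CC(C)=CCC[C@@H](C)[C@H](ONc1ccccc1)C=O | intermediate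
6 | (2S,3R)-2-(anilinooxy)-3,7-dimethyloct-6-en-1-ol | CC(C)=CCC[C@@H](C)[C@H](ONc1ccccc1)CO | intermediate
7 | (2S,3R)-3,7-dimethyloct-6-ene-1,2-diol | CC(C)=CCC[C@@H](C)[C@H](O)CO | intermediate
8 | (2S,3R)-3,7-dimethyl-1,2-bis(triethylsilyloxy)oct-6-ene | CC(C)=CCC[C@@H](C)[C@H](O[Si](CC)(CC)CC)CO[Si](CC)(CC)CC | intermediate
9 | (2S,3R)-3,7-dimethyl-2-(triethylsilyloxy)oct-6-enal | CC(C)=CCC[C@@H](C)[C@H](O[Si](CC)(CC)CC)C=O | intermediate
10 | diethyl (1-lithio-2-methylpropyl)phosphonate | [Li]C(C(C)C)P(=O)(OCC)OCC | intermediate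
11 | diethyl [(5S,6R)-4-hydroxy-2,6,10-trimethyl-5-(triethylsilyloxy)undec-9-en-3-yl]phosphonate (C3/C4 epimers) | CC(C)=CCC[C@@H](C)[C@H](O[Si](CC)(CC)CC)C(O)C(C(C)C)P(=O)(OCC)OCC | intermediate
12 | diethyl [(5S,6R)-2,6,10-trimethyl-4-oxo-5-(triethylsilyloxy)undec-9-en-3-yl]phosphonate (C3 epimers; fragment A) | CC(C)=CCC[C@@H](C)[C@H](O[Si](CC)(CC)CC)C(=O)C(C(C)C)P(=O)(OCC)OCC | intermediate
13 | nerol, (2Z)-3,7-dimethylocta-2,6-dien-1-ol | CC(C)=CCC/C(C)=C\CO | starting material
14 | [(2S,3R)-3-methyl-3-(4-methylpent-3-en-1-yl)oxiran-2-yl]methanol | OC[C@@H]1O[C@]1(C)CCC=C(C)C | intermediate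
15 | triethylsilyl ether of 14 | CC[Si](CC)(CC)OC[C@@H]1O[C@]1(C)CCC=C(C)C | intermediate
16 | ozonide (1,2,4-trioxolane) of 15 | CC[Si](CC)(CC)OC[C@@H]1O[C@]1(C)CCC2OOC(C)(C)O2 | intermediate
17 | 3-[(2R,3S)-2-methyl-3-(triethylsilyloxymethyl)oxiran-2-yl]propanal | CC[Si](CC)(CC)OC[C@@H]1O[C@]1(C)CCC=O | intermediate
18 | ethyl (triphenylphosphoranylidene)acetate | CCOC(=O)C=P(c1ccccc1)(c1ccccc1)c1ccccc1 | starting material
19 | ethyl iodo(triphenylphosphoranylidene)acetate | CCOC(=O)C(I)=P(c1ccccc1)(c1ccccc1)c1ccccc1 | intermediate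
20 | ethyl (2Z)-2-iodo-5-[(2R,3S)-2-methyl-3-(triethylsilyloxymethyl)oxiran-2-yl]pent-2-enoate | CC[Si](CC)(CC)OC[C@@H]1O[C@]1(C)CC/C=C(\I)C(=O)OCC | intermediate
21 | (2Z)-2-iodo-5-[(2R,3S)-2-methyl-3-(triethylsilyloxymethyl)oxiran-2-yl]pent-2-en-1-ol | CC[Si](CC)(CC)OC[C@@H]1O[C@]1(C)CC/C=C(\I)CO | intermediate
22 | tert-butyldimethylsilyl ether of 21 | CC[Si](CC)(CC)OC[C@@H]1O[C@]1(C)CC/C=C(\I)CO[Si](C)(C)C(C)(C)C | intermediate
23 | (2R,3R)-3-[(3Z)-5-(tert-butyldimethylsilyloxy)-4-iodopent-3-en-1-yl]-3-methyloxirane-2-carbaldehyde (fragment B) | O=C[C@@H]1O[C@]1(C)CC/C=C(\I)CO[Si](C)(C)C(C)(C)C | intermediate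
24 | seco enone: open chain with 1E enone, 3S,4R epoxide, 7Z 8-iodoalkene, 12R, 13S, C9=CMe2 end, O13 triethylsilyl, O15 tert-butyldimethylsilyl | CC(C)=CCC[C@@H](C)[C@H](O[Si](CC)(CC)CC)C(=O)/C(C(C)C)=C/[C@@H]1O[C@]1(C)CC/C=C(\I)CO[Si](C)(C)C(C)(C)C | intermediate
25 | vicinal diol from 24 (C9–OH and CMe2–OH) | CC(C)(O)C(O)CC[C@@H](C)[C@H](O[Si](CC)(CC)CC)C(=O)/C(C(C)C)=C/[C@@H]1O[C@]1(C)CC/C=C(\I)CO[Si](C)(C)C(C)(C)C | intermediate
26 | seco aldehyde: as 24 with C9 as aldehyde | O=CCC[C@@H](C)[C@H](O[Si](CC)(CC)CC)C(=O)/C(C(C)C)=C/[C@@H]1O[C@]1(C)CC/C=C(\I)CO[Si](C)(C)C(C)(C)C | intermediate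
27 | C8 alkenylchromium dichloride of 26 (trivalent chromium, chiral ligand not drawn) | O=CCC[C@@H](C)[C@H](O[Si](CC)(CC)CC)C(=O)/C(C(C)C)=C/[C@@H]1O[C@]1(C)CC/C=C(\[Cr](Cl)Cl)CO[Si](C)(C)C(C)(C)C | intermediate
28 | macrocyclic allylic alcohol (1E,3S,4R,7Z,9S,12R,13S), O13 triethylsilyl, O15 tert-butyldimethylsilyl | O[C@H]1CC[C@@H](C)[C@H](O[Si](CC)(CC)CC)C(=O)/C(C(C)C)=C/[C@@H]2O[C@]2(C)CC/C=C1/CO[Si](C)(C)C(C)(C)C | intermediate
29 | macrocyclic alcohol (1E,3S,4R,8S,9S,12R,13S), silyl groups as in 28 | O[C@H]1CC[C@@H](C)[C@H](O[Si](CC)(CC)CC)C(=O)/C(C(C)C)=C/[C@@H]2O[C@]2(C)CCC[C@H]1CO[Si](C)(C)C(C)(C)C | intermediate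
30 | bis-silyl diketone (1E,3S,4R,8S,12R,13S) | O=C1CC[C@@H](C)[C@H](O[Si](CC)(CC)CC)C(=O)/C(C(C)C)=C/[C@@H]2O[C@]2(C)CCC[C@H]1CO[Si](C)(C)C(C)(C)C | intermediate
31 | CNP0110598.2 (1E,3S,4R,8S,12R,13S) | CC(C)/C1=C\[C@@H]2O[C@]2(C)CCC[C@@H](CO)C(=O)CC[C@@H](C)[C@H](O)C1=O | target

**Count and risks**

Total steps: 20. Longest linear sequence: 13 steps (nerol 13 to target 31, steps 8–20).

Step 17 is the most exposed. Intermolecular coupling may outrun ring closure, the ligand may give poor facial control at C9, and divalent chromium may attack the γ,δ-epoxy enone. The fallback moves the ring closure to C1=C2 and sets out from 12 and 22. Lemieux–Johnson cleavage of 12 (OsO4, NaIO4, 2,6-lutidine) gives the aldehyde phosphonate F1. A chromium/nickel coupling controlled by the (R)-sulfonamide ligand, run intermolecularly with 22, gives the 9S allylic alcohol F2. Directed hydrogenation as in step 18 gives the 8S,9S alcohol F3. One Swern oxidation turns C9–OH into the ketone and the primary triethylsilyl ether into the C2 aldehyde, giving the keto aldehyde F4. An intramolecular Horner–Wadsworth–Emmons reaction (LiCl, i-Pr2NEt, MeCN, high dilution) then closes the ring and comes back to the route at 30.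

Step 18 may fail through poor facial selectivity, or through rhodium-induced alkene migration or redox isomerisation that gives the ketone without control at C8. The fallback replaces the hydroxyl relay by reagent control and sets out from 28. Dess–Martin oxidation gives the cross-conjugated macrocyclic dienedione F5. HF·pyridine removes both silyl groups to give the dihydroxy dienedione F6. Hydroxyl-directed asymmetric hydrogenation of the 2-(hydroxymethyl)enone (H2, 50 bar, Ru(OAc)2[(S)-BINAP], CH2Cl2/MeOH) then comes back at 31; the (S)-ligand is predicted from the geraniol/nerol face rule for allylic alcohols.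

Step 15 may fail through slow olefination by the hindered α-isopropyl phosphonate, erosion of E selectivity, or base-induced epimerisation at C13. The fallback is an aldol–elimination sequence that sets out from 9. Addition of i-BuMgBr gives the secondary alcohol F7, and Dess–Martin oxidation gives the isobutyl ketone F8. Kinetic enolisation on the CH2 side (LDA, THF, −78 °C) and addition of 23 gives the aldol F9. Mesylation (MsCl, Et3N) gives the mesylate F10, and elimination with DBU comes back at 24.

**Further compounds**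

F1 | step 17 | diethyl [(5S,6R)-2,6-dimethyl-4,9-dioxo-5-(triethylsilyloxy)nonan-3-yl]phosphonate (C9 aldehyde of fragment A) | O=CCC[C@@H](C)[C@H](O[Si](CC)(CC)CC)C(=O)C(C(C)C)P(=O)(OCC)OCC
F2 | step 17 | open-chain 9S allylic alcohol from F1 and 22 (7Z; C1 phosphonate; O2 and O13 triethylsilyl; O15 tert-butyldimethylsilyl) | CCOP(=O)(OCC)C(C(C)C)C(=O)[C@@H](O[Si](CC)(CC)CC)[C@H](C)CC[C@H](O)/C(CO[Si](C)(C)C(C)(C)C)=C\CC[C@@]1(C)O[C@H]1CO[Si](CC)(CC)CC
F3 | step 17 | open-chain 8S,9S alcohol (hydrogenated F2) | CCOP(=O)(OCC)C(C(C)C)C(=O)[C@@H](O[Si](CC)(CC)CC)[C@H](C)CC[C@H](O)[C@H](CO[Si](C)(C)C(C)(C)C)CCC[C@@]1(C)O[C@H]1CO[Si](CC)(CC)CC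
F4 | step 17 | open-chain C9 ketone, C2 aldehyde, C1 phosphonate (8S) | CCOP(=O)(OCC)C(C(C)C)C(=O)[C@@H](O[Si](CC)(CC)CC)[C@H](C)CCC(=O)[C@H](CO[Si](C)(C)C(C)(C)C)CCC[C@@]1(C)O[C@H]1C=O
F5 | step 18 | macrocyclic dienedione (1E,7Z; C9 ketone), silyl groups as in 28 | O=C1CC[C@@H](C)[C@H](O[Si](CC)(CC)CC)C(=O)/C(C(C)C)=C/[C@@H]2O[C@]2(C)CC/C=C1/CO[Si](C)(C)C(C)(C)C
F6 | step 18 | macrocyclic dihydroxy dienedione (1E,7Z; 7,8-didehydro target) | O=C1CC[C@@H](C)[C@H](O)C(=O)/C(C(C)C)=C/[C@@H]2O[C@]2(C)CC/C=C1/CO
F7 | step 15 | (5S,6R)-2,6,10-trimethyl-5-(triethylsilyloxy)undec-9-en-4-ol (C4 epimers) | CC(C)=CCC[C@@H](C)[C@H](O[Si](CC)(CC)CC)C(O)CC(C)C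
F8 | step 15 | (5S,6R)-2,6,10-trimethyl-5-(triethylsilyloxy)undec-9-en-4-one | CC(C)=CCC[C@@H](C)[C@H](O[Si](CC)(CC)CC)C(=O)CC(C)C
F9 | step 15 | aldol of F8 and 23 (C2–OH; C1 and C2 epimers) | CC(C)=CCC[C@@H](C)[C@H](O[Si](CC)(CC)CC)C(=O)C(C(C)C)C(O)[C@@H]1O[C@]1(C)CC/C=C(\I)CO[Si](C)(C)C(C)(C)C
F10 | step 15 | C2 mesylate of F9 | CC(C)=CCC[C@@H](C)[C@H](O[Si](CC)(CC)CC)C(=O)C(C(C)C)C(OS(C)(=O)=O)[C@@H]1O[C@]1(C)CC/C=C(\I)CO[Si](C)(C)C(C)(C)C
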